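(The data were generated by integration from invented constants; scatter was added.)

Slowness is the first thing these runs show: at 20.0 h the north-west run, with twice the loading of Monday's and Friday's flasks, holds just 13.6% left-handed product and 2.6% right-handed product.

| setting | west | north-east | north-west | Monday's | Friday's |
|---|---|---|---|---|---|
| left-handed substrate | 0.25 M | 0.38 M | 0.50 M | 0.50 M | 0.50 M |
| right-handed substrate | 0.25 M | 0.38 M | 0.50 M | 0.50 M | 0.50 M |
| reagent | 1 equiv | 1 equiv | 1 equiv | 1.00 equiv | 1.00 equiv |
| precatalyst | 5 mol% | 5 mol% | 10 mol% | 5 mol% | 5 mol% |
| remark | run made earlier | run made earlier | run made earlier |  |  |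
| time |  |  |  | 25 h | 50 h |

- west (time / h: left-handed product / %, right-handed product / %): 4.00: 0, 0.6; 8.00: 0.3, 0; 12.0: 0.9, 0.7; 15.0: 2.1, 1.1; 20.0: 2.9, 1.1
- north-east (time / h: left-handed product / %, right-handed product / %): 4.00: 0.3, 0; 8.00: 0.7, 0.6; 12.0: 2.2, 1.2; 15.0: 3.8, 0.4; 20.0: 5.7, 1.1
- north-west (time / h: left-handed product / %, right-handed product / %): 1.50: 0, 0; 3.00: 0.7, 0; 6.00: 1.9, 0; 10.0: 4.7, 1.1; 20.0: 13.6, 2.6

(scatter of a reading: 0.5 percentage points)

- free catalyst is single-handed; left-handed substrate and right-handed substrate are mirror images of each other, charged as a racemate, each of them at the stated concentration
- what was read earlier has a scatter of 0.5 percentage points, one standard deviation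
- an excess is the difference of the two amounts in percent of their sum
- an excess is below zero if the other one leads

- which one finishes higher in excess of left-handed product over right-handed product in the product ("neither" within 2 percentage points) (Monday's / Friday's / neither)
- excess of left-handed product over right-handed product in the product at the end, Monday's
- excess of left-handed product over right-handed product in the product at the end, Friday's

The excess is asked, not the yield, so I divide the two product rates and let time drop out. My carried quantity is the selectivity factor s, left-handed product made per right-handed product made at equal substrate, 4.62, read from the summed last readings of the three runs. It remains a reading, since each small right-handed figure carries a scatter of 0.5 percentage points.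

Next comes the left-handed product. The north-west run gains 8.9 points between 10.0 h and 20.0 h. Monday's and Friday's flasks have half its loading, so I take half its amount and half its hourly gain, which gives 9.03% at 25 h and 20.2% at 50 h. On that reckoning 81.9% and 59.6% of the left-handed substrate remain. If the two substrates compete with s held constant, the fraction of right-handed substrate remaining is the s-th root of those fractions, which makes 2.11% and 5.28% right-handed product, provided each product keeps the hand it was made with. My excesses are 62.2% for Monday's and 58.5% for Friday's, so I commit to Monday's, ahead by 3.7 points, which is more than the margin.

The forecast gives Monday's, with 60% and 56%, in its words “Monday's finishes higher, though only modestly”, and my Friday's number is higher than its own.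

The flask gives Monday's, with 56.5% and 33.2%.

    free catalyst + left-handed substrate ⇌ catalyst intermediate A (K = 25.0 /M, k = 11.0 /M/h)
    reagent + catalyst intermediate A → free catalyst + left-handed product (k = 1.90 /M/h)
    precatalyst → free catalyst (k = 0.0350 /h)
    free catalyst + right-handed substrate ⇌ catalyst intermediate B (K = 1.10 /M, k = 21.0 /M/h)
    left-handed product ⇌ right-handed product (k = 0.0260 /h)
    reagent + catalyst intermediate B → free catalyst + right-handed product (k = 0.820 /M/h)

The link to reforge is my rule that product keeps its hand: the scheme has left-handed product going over to right-handed product, with a forward half-life of 27 h. Friday's flask holds 9.98% right-handed product where I reckoned 5.28%, yet its right-handed substrate has lost 2.2 points, and its product ratio is 2.00, lower than s. The neighbouring flask, Friday's with 4.00 equiv of reagent, keeps 3.2% of its left-handed substrate, so s gives 47.5% of the right-handed substrate; it keeps 62%, has lost 19 points against 30.5% right-handed product, and stands at an excess of 8.97%.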